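**Plan**
- Retrosynthesis: the C4 ketone is traced back to a C4–OMe ether; ring C is then cut at O1–C2 and C3–C4 into salicylaldehyde 9 (ring A), trimethyl orthoformate 15 and styrene 14 (ring B).
- Enabling feature: O1–C8a–C4a–C4 is an oxa-diene once C4 is an oxocarbenium carbon held by the para oxygen O7; C2–C3 is the vinyl group of a p-alkoxystyrene whose arene is ring B.
- Fragment 9 is cut at aryl–CHO and aryl–prenyl (back to resorcinol); fragment 14 at aryl–vinyl, the chroman O–C bond and two aryl–prenyl bonds (back to 4-bromophenol and prenyl bromide).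
- Forward ring order: ring A is bought, the dimethylchroman ring on ring B closes in step 7, ring C closes last in step 9; ether hydrolysis, oxidation and desilylation finish.
- Stereochemistry: the only stereocentre, C2 (S), is set in step 9 by a chiral Brønsted acid; C4 is left uncontrolled because it ends as the carbonyl.

Key step: step 9

Remark on the chemistry (assumption): the antipode of the chiral acid that leads to 2S cannot be predicted safely; it is fixed in a first screen, and the route is written for that catalyst.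

**Route**

Step 1
Reactants: 1 resorcinol
Product: 2 1,3-bis(methoxymethoxy)benzene
Conditions: MOMCl (2.5 equiv), i-Pr2NEt (3 equiv), CH2Cl2, 0 °C → rt
Reagents that add atoms: chloromethyl methyl ether, COCCl
Why: Twofold O-alkylation of the phenols (Williamson-type MOM ether formation) installs the two groups that direct both later lithiations.

Step 2
Reactants: 2 1,3-bis(methoxymethoxy)benzene, 3 prenyl bromide (1-bromo-3-methylbut-2-ene)
Product: 5 1,3-bis(methoxymethoxy)-2-(3-methylbut-2-enyl)benzene, via 2-lithio-1,3-bis(methoxymethoxy)benzene 4 (not isolated)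
Conditions: n-BuLi (1.1 equiv), THF, 0 °C → rt; then CuI (10 mol%), 3 (1.2 equiv), –78 °C → rt
Reagents that add atoms: none
Why: Directed ortho-metalation occurs at C2 between the two cooperating OMOM groups, and copper-catalysed SN2 allylation of the aryllithium with the primary allylic bromide should give the linear prenyl arene.

Step 3
Reactants: 5 1,3-bis(methoxymethoxy)-2-(3-methylbut-2-enyl)benzene
Product: 7 2,4-bis(methoxymethoxy)-3-(3-methylbut-2-enyl)benzaldehyde, via [2,4-bis(methoxymethoxy)-3-(3-methylbut-2-enyl)phenyl]lithium 6 (not isolated)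
Conditions: n-BuLi (1.2 equiv), TMEDA (1.2 equiv), THF, 0 °C; DMF (2 equiv), 0 °C → rt; H2O
Reagents that add atoms: N,N-dimethylformamide, CN(C)C=O
Why: A second directed ortho-metalation next to one OMOM group (C4 and C6 are equivalent by symmetry) followed by formylation of the aryllithium with DMF (Bouveault-type); coordination-driven ring lithiation is expected to outrun deprotonation of the benzylic–allylic CH2.

Step 4
Reactants: 7 2,4-bis(methoxymethoxy)-3-(3-methylbut-2-enyl)benzaldehyde
Product: 8 2,4-dihydroxy-3-(3-methylbut-2-enyl)benzaldehyde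
Conditions: 3 M aq. HCl, MeOH, rt → 40 °C
Reagents that add atoms: none
Why: Acid-catalysed acetal cleavage (transacetalisation to methylal) removes both MOM ethers; dilute acid at modest temperature, as usual for prenylated phenols, should not cyclise the ortho-prenylphenol to a chroman.

Step 5
Reactants: 8 2,4-dihydroxy-3-(3-methylbut-2-enyl)benzaldehyde
Product: 9 2-hydroxy-3-(3-methylbut-2-enyl)-4-(triisopropylsilyloxy)benzaldehyde
Conditions: TIPSCl (1.05 equiv), imidazole (2 equiv), DMF, 0 °C → rt
Reagents that add atoms: chlorotriisopropylsilane, CC(C)[Si](Cl)(C(C)C)C(C)C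
Why: Selective O-silylation of the 4-OH; the 2-OH is tied up in the hydrogen bond to the aldehyde and is far less nucleophilic, a selectivity general for 2,4-dihydroxybenzaldehydes.

Step 6
Reactants: 10 4-bromophenol, 3 prenyl bromide
Product: 11 4-bromo-2,6-bis(3-methylbut-2-enyl)phenol
Conditions: NaH (2.2 equiv), toluene, 0 °C → rt; 3 (2.2 equiv), rt
Reagents that add atoms: none
Why: ortho-C-Allylation of the sodium phenoxide in a non-polar solvent, run twice in one flask; the tight ion pair disfavours O-alkylation and bromine blocks the para position, as known for the double ortho-prenylation of 4-halophenols.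

Step 7
Reactants: 11 4-bromo-2,6-bis(3-methylbut-2-enyl)phenol
Product: 12 6-bromo-2,2-dimethyl-8-(3-methylbut-2-enyl)chroman
Conditions: Amberlyst 15, CH2Cl2, rt (stopped when 11 is consumed)
Reagents that add atoms: none
Why: Acid-catalysed Markovnikov hydroalkoxylation (cycloetherification) of one ortho-prenyl group by the phenol gives the 2,2-dimethylchroman; the single OH allows only one closure, and the second prenyl group has no internal nucleophile and should survive the mild solid acid.

Step 8
Reactants: 12 6-bromo-2,2-dimethyl-8-(3-methylbut-2-enyl)chroman, 13 vinylboronic acid pinacol ester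
Product: 14 2,2-dimethyl-8-(3-methylbut-2-enyl)-6-vinylchroman
Conditions: PdCl2(dppf) (3 mol%), K2CO3 (3 equiv), 1,4-dioxane/H2O (5:1), 85 °C
Reagents that add atoms: none
Why: Suzuki–Miyaura cross-coupling of the unhindered aryl bromide with the vinyl boronate; the trisubstituted prenyl alkene does not take part.

Step 9
Reactants: 9 2-hydroxy-3-(3-methylbut-2-enyl)-4-(triisopropylsilyloxy)benzaldehyde, 15 trimethyl orthoformate, 14 2,2-dimethyl-8-(3-methylbut-2-enyl)-6-vinylchroman
Product: 17 (2S)-2-[2,2-dimethyl-8-(3-methylbut-2-enyl)chroman-6-yl]-4-methoxy-8-(3-methylbut-2-enyl)-7-(triisopropylsilyloxy)chroman (both C4 epimers), via dimethyl acetal 16 (not isolated)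
Conditions: 3,3'-bis(2,4,6-triisopropylphenyl)-BINOL N-triflylphosphoramide (10 mol%, the enantiomer that gives the 2S product), 15 (1.5 equiv), 5 Å MS, toluene, 0 °C; then 14 (1.2 equiv), –40 → –20 °C
Reagents that add atoms: none
Why: Proposed new method: acid-catalysed exchange with 15 turns 9 into acetal 16, which loses methanol to the O7-stabilised C4 oxocarbenium ion (a protonated 4-methoxy ortho-quinone methide) paired with the chiral phosphoramide anion; the vinyl CH2 of 14 adds to C4 and the phenol oxygen captures the resulting p-alkoxybenzyl cation at C2. The closest known reactions are the racemic Lewis- or Brønsted-acid three-component synthesis of 4-alkoxy-2-arylchromans from salicylaldehydes, orthoformates and styrenes, and chiral Brønsted acid catalysed [4+2] cycloadditions of in situ formed ortho-quinone methides with styrenes. Ring C closes by an asynchronous inverse-electron-demand oxa-[4+2] cycloaddition, C3–C4 forming first and O1–C2 completing as a formally 6-exo-trig capture of the cation. The C2 configuration is controlled by the chiral counter-anion, which is hydrogen-bonded to the phenol OH and shields one face of the benzylic cation during C–O bond formation; C4 is left uncontrolled, and if the two C4 epimers should differ in purity at C2 only the better one is carried on. Regiochemistry (oxygen to the benzylic carbon) follows cation stability; the vinyl group should react in preference to the three prenyl alkenes because the p-alkoxystyrene is the stronger π-nucleophile and gives the better-stabilised cation, and the weak acid at low temperature should spare the silyl ether and the ortho-prenylphenol.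

Step 10
Reactants: 17 (2S)-4-methoxyflavan (both C4 epimers)
Product: 18 (2S)-2-[2,2-dimethyl-8-(3-methylbut-2-enyl)chroman-6-yl]-8-(3-methylbut-2-enyl)-7-(triisopropylsilyloxy)chroman-4-ol (both C4 epimers)
Conditions: TsOH·H2O (10 mol%), THF/H2O (2:1), rt
Reagents that add atoms: water, O
Why: SN1 solvolysis of the benzylic methyl ether through the O7/O1-stabilised C4 cation; the large excess of water drives the exchange, room temperature limits E1 loss to the flav-3-ene, and C2 is untouched because the C2–O1 bond stays intact.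

Step 11
Reactants: 18 (2S)-flavan-4-ol (both C4 epimers)
Product: 19 (2S)-2-[2,2-dimethyl-8-(3-methylbut-2-enyl)chroman-6-yl]-8-(3-methylbut-2-enyl)-7-(triisopropylsilyloxy)chroman-4-one
Conditions: Dess–Martin periodinane (1.3 equiv), CH2Cl2, 0 °C → rt
Reagents that add atoms: none
Why: Dess–Martin oxidation of the secondary benzylic alcohol; both C4 epimers converge on one ketone, the non-basic medium avoids retro-oxa-Michael opening at C2, and the prenyl alkenes are inert.

Step 12
Reactants: 19 (2S)-7-silyloxyflavanone
Product: 20 (2S)-2-[2,2-dimethyl-8-(3-methylbut-2-enyl)chroman-6-yl]-7-hydroxy-8-(3-methylbut-2-enyl)chroman-4-one (target)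
Conditions: TBAF (1.1 equiv), AcOH (1.2 equiv), THF, 0 °C
Reagents that add atoms: none
Why: Fluoride-driven cleavage of the aryl silyl ether; the acetic acid buffer keeps the phenoxide protonated, so base-induced ring opening to the chalcone, which would racemise C2, is not expected.

**Compound list**

1 | resorcinol | Oc1cccc(O)c1 | starting material
2 | 1,3-bis(methoxymethoxy)benzene | COCOc1cccc(OCOC)c1 | intermediate
3 | prenyl bromide | CC(C)=CCBr | starting material
4 | 2-lithio-1,3-bis(methoxymethoxy)benzene | [Li]c1c(OCOC)cccc1OCOC | intermediate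
5 | 1,3-bis(methoxymethoxy)-2-(3-methylbut-2-enyl)benzene | COCOc1cccc(OCOC)c1CC=C(C)C | intermediate
6 | [2,4-bis(methoxymethoxy)-3-(3-methylbut-2-enyl)phenyl]lithium | [Li]c1ccc(OCOC)c(CC=C(C)C)c1OCOC | intermediate
7 | 2,4-bis(methoxymethoxy)-3-(3-methylbut-2-enyl)benzaldehyde | COCOc1ccc(C=O)c(OCOC)c1CC=C(C)C | intermediate
8 | 2,4-dihydroxy-3-(3-methylbut-2-enyl)benzaldehyde | CC(C)=CCc1c(O)ccc(C=O)c1O | intermediate
9 | 2-hydroxy-3-(3-methylbut-2-enyl)-4-(triisopropylsilyloxy)benzaldehyde | CC(C)=CCc1c(O)c(C=O)ccc1O[Si](C(C)C)(C(C)C)C(C)C | intermediate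
10 | 4-bromophenol | Oc1ccc(Br)cc1 | starting material
11 | 4-bromo-2,6-bis(3-methylbut-2-enyl)phenol | CC(C)=CCc1cc(Br)cc(CC=C(C)C)c1O | intermediate
12 | 6-bromo-2,2-dimethyl-8-(3-methylbut-2-enyl)chroman | CC(C)=CCc1cc(Br)cc2c1OC(C)(C)CC2 | intermediate
13 | vinylboronic acid pinacol ester | C=CB1OC(C)(C)C(C)(C)O1 | starting material
14 | 2,2-dimethyl-8-(3-methylbut-2-enyl)-6-vinylchroman | C=Cc1cc(CC=C(C)C)c2OC(C)(C)CCc2c1 | intermediate
15 | trimethyl orthoformate | COC(OC)OC | starting material
16 | 2-(dimethoxymethyl)-6-(3-methylbut-2-enyl)-5-(triisopropylsilyloxy)phenol (dimethyl acetal of 9) | COC(OC)c1ccc(O[Si](C(C)C)(C(C)C)C(C)C)c(CC=C(C)C)c1O | intermediate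
17 | (2S)-2-[2,2-dimethyl-8-(3-methylbut-2-enyl)chroman-6-yl]-4-methoxy-8-(3-methylbut-2-enyl)-7-(triisopropylsilyloxy)chroman, C4 epimers | COC1C[C@@H](c2cc(CC=C(C)C)c3OC(C)(C)CCc3c2)Oc2c(CC=C(C)C)c(O[Si](C(C)C)(C(C)C)C(C)C)ccc12 | intermediate
18 | (2S)-2-[2,2-dimethyl-8-(3-methylbut-2-enyl)chroman-6-yl]-8-(3-methylbut-2-enyl)-7-(triisopropylsilyloxy)chroman-4-ol, C4 epimers | OC1C[C@@H](c2cc(CC=C(C)C)c3OC(C)(C)CCc3c2)Oc2c(CC=C(C)C)c(O[Si](C(C)C)(C(C)C)C(C)C)ccc12 | intermediate
19 | (2S)-2-[2,2-dimethyl-8-(3-methylbut-2-enyl)chroman-6-yl]-8-(3-methylbut-2-enyl)-7-(triisopropylsilyloxy)chroman-4-one | O=C1C[C@@H](c2cc(CC=C(C)C)c3OC(C)(C)CCc3c2)Oc2c(CC=C(C)C)c(O[Si](C(C)C)(C(C)C)C(C)C)ccc12 | intermediate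
20 | (2S)-2-[2,2-dimethyl-8-(3-methylbut-2-enyl)chroman-6-yl]-7-hydroxy-8-(3-methylbut-2-enyl)chroman-4-one | CC(C)=CCc1cc([C@@H]2CC(=O)c3ccc(O)c(CC=C(C)C)c3O2)cc2c1OC(C)(C)CC2 | target

**Step count**

Total: 12 steps. Longest linear sequence: 9 steps (steps 1–5 and 9–12, from resorcinol).

**Steps most likely to fail**

Step 9. Facial selectivity at C2 may be poor if the cation pathway is loosely ion-paired; the styrene may oligomerise under acid, or ionisation of the acetal may be too slow at low temperature. The fallback uses known chemistry and sets out from 9, 14 and 15. The three components are combined under an achiral Lewis acid (Yb(OTf)3, 5 mol%, CH2Cl2, rt), again through acetal 16, to give the racemic 4-methoxyflavan F1. F1 is hydrolysed as in step 10 to the racemic flavan-4-ol F2 and oxidised as in step 11 to the racemic 7-silyloxyflavanone F3. F3 is then resolved kinetically by asymmetric transfer hydrogenation (Ru–TsDPEN catalyst, HCO2H/Et3N, rt, run to slightly beyond half conversion), using the catalyst antipode that consumes the 2R ketone. The 2R ketone is reduced to the cis-(2R,4R)-flavan-4-ol F4, which is removed by chromatography; the unreduced 2S ketone is 19, where the route resumes.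

Step 10. The C4 cation may lose a C3 proton to give the flav-3-ene instead of taking up water, and acid may open the C2–O1 bond and erode the configuration at C2. The fallback sets out from 9 and 14 and carries the C4 oxygen as an ether that is removed without forming the C4 cation. The annulation of step 9 is run with commercial triallyl orthoformate in place of 15; it passes through the diallyl acetal F5 and gives the (2S)-4-allyloxyflavan F6. Isomerisation of the allyl ether with H2-activated [Ir(cod)(PMePh2)2]PF6 in THF gives the (2S)-4-(prop-1-enyloxy)flavan F7, which the prenyl alkenes should survive. Enol ether hydrolysis at pH 3–4 (PPTS, acetone/H2O, rt) then gives 18, where the route resumes.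

Step 3. The base may deprotonate the benzylic–allylic CH2 instead of the ring (lateral lithiation), so that the formyl group ends up in the side chain. The fallback sets out from 5 and formylates without an organolithium. Both MOM ethers are removed first (3 M HCl, MeOH, rt) to give 2-(3-methylbut-2-enyl)resorcinol F8. Magnesium-mediated ortho-formylation (MgCl2, Et3N, paraformaldehyde, MeCN, reflux; limited paraformaldehyde to avoid double formylation) then gives 8, since C4 and C6 of F8 are equivalent; the route resumes at 8.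

**Further compounds**

F1 | step 9 | racemic 2-[2,2-dimethyl-8-(3-methylbut-2-enyl)chroman-6-yl]-4-methoxy-8-(3-methylbut-2-enyl)-7-(triisopropylsilyloxy)chroman | COC1CC(c2cc(CC=C(C)C)c3OC(C)(C)CCc3c2)Oc2c(CC=C(C)C)c(O[Si](C(C)C)(C(C)C)C(C)C)ccc12
F2 | step 9 | racemic 2-[2,2-dimethyl-8-(3-methylbut-2-enyl)chroman-6-yl]-8-(3-methylbut-2-enyl)-7-(triisopropylsilyloxy)chroman-4-ol | OC1CC(c2cc(CC=C(C)C)c3OC(C)(C)CCc3c2)Oc2c(CC=C(C)C)c(O[Si](C(C)C)(C(C)C)C(C)C)ccc12
F3 | step 9 | racemic 2-[2,2-dimethyl-8-(3-methylbut-2-enyl)chroman-6-yl]-8-(3-methylbut-2-enyl)-7-(triisopropylsilyloxy)chroman-4-one | O=C1CC(c2cc(CC=C(C)C)c3OC(C)(C)CCc3c2)Oc2c(CC=C(C)C)c(O[Si](C(C)C)(C(C)C)C(C)C)ccc12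
F4 | step 9 | cis-(2R,4R)-2-[2,2-dimethyl-8-(3-methylbut-2-enyl)chroman-6-yl]-8-(3-methylbut-2-enyl)-7-(triisopropylsilyloxy)chroman-4-ol | O[C@@H]1C[C@H](c2cc(CC=C(C)C)c3OC(C)(C)CCc3c2)Oc2c(CC=C(C)C)c(O[Si](C(C)C)(C(C)C)C(C)C)ccc12
F5 | step 10 | 2-[bis(allyloxy)methyl]-6-(3-methylbut-2-enyl)-5-(triisopropylsilyloxy)phenol | C=CCOC(OCC=C)c1ccc(O[Si](C(C)C)(C(C)C)C(C)C)c(CC=C(C)C)c1O
F6 | step 10 | (2S)-4-allyloxy-2-[2,2-dimethyl-8-(3-methylbut-2-enyl)chroman-6-yl]-8-(3-methylbut-2-enyl)-7-(triisopropylsilyloxy)chroman, C4 epimers | C=CCOC1C[C@@H](c2cc(CC=C(C)C)c3OC(C)(C)CCc3c2)Oc2c(CC=C(C)C)c(O[Si](C(C)C)(C(C)C)C(C)C)ccc12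
F7 | step 10 | (2S)-2-[2,2-dimethyl-8-(3-methylbut-2-enyl)chroman-6-yl]-8-(3-methylbut-2-enyl)-4-(prop-1-enyloxy)-7-(triisopropylsilyloxy)chroman, C4 epimers | CC=COC1C[C@@H](c2cc(CC=C(C)C)c3OC(C)(C)CCc3c2)Oc2c(CC=C(C)C)c(O[Si](C(C)C)(C(C)C)C(C)C)ccc12
F8 | step 3 | 2-(3-methylbut-2-enyl)resorcinol | CC(C)=CCc1c(O)cccc1O
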